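**Retrosynthetic overview**

1. Target ⇐ global O‑debenzylation ⇐ Suzuki–Miyaura union (5–5' biaryl bond, made last) of two benzyl‑protected olivil‑type oxolanes; unit A carries Cl on its C2‑aryl ring, unit B on its benzyl ring.
2. Each oxolane ⇐ α‑benzyl‑α‑hydroxy‑γ‑lactone (C=O → CH2); C8' is set by enolate benzylation, then enolate hydroxylation, both anti to the C8 arm.
3. Each γ‑lactone ⇐ Baeyer–Villiger ring expansion of a trans‑2‑aryl‑3‑(benzyloxymethyl)cyclobutanone (1,2‑shift of the benzylic carbon to oxygen with retention). The lactone ring is the oxolane ring of the target, so the two oxolanes (unit A and unit B, in parallel) are the only rings formed.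
4. Each cyclobutanone ⇐ new enantioselective desymmetrising α‑arylation of 3‑[(benzyloxy)methyl]cyclobutanone with an aryl bromide; this sets C8 and, through trans control, C7.
5. Aryl bromides and benzylic bromides ⇐ catechol by O‑methylation, bromination, (chlorination), benzylation, Br/Li exchange–formaldehyde and PBr3.

Assumption: formaldehyde 5 is handled as dry paraformaldehyde; locants C7, C8, C9, C7', C8', C9' follow lignan (olivil) numbering within each unit.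

**Route**

Step 1
Reactants: 1 catechol
Product: 2 guaiacol (2‑methoxyphenol)
Conditions: MeI (1.0 equiv), K2CO3 (1.0 equiv), acetone, 56 °C; distil
Reagents that add atoms: iodomethane, CI
Why: Williamson ether synthesis in which the mono‑phenoxide is methylated once and the mixture with catechol and veratrole is resolved by distillation; no stereocentre is involved.

Step 2
Reactants: 2 guaiacol
Product: 3 4‑bromo‑2‑methoxyphenol
Conditions: NBS (1.0 equiv), MeCN, 0 °C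
Reagents that add atoms: N‑bromosuccinimide, O=C1CCC(=O)N1Br
Why: Electrophilic aromatic bromination in which the free hydroxyl is the stronger director and bromine enters para to it.

Step 3
Reactants: 3 4‑bromo‑2‑methoxyphenol
Product: 4 1‑(benzyloxy)‑4‑bromo‑2‑methoxybenzene
Conditions: BnBr, K2CO3, DMF, rt
Reagents that add atoms: benzyl bromide, BrCc1ccccc1
Why: Williamson O‑benzylation of the phenol, giving an ether that survives every later step until the final hydrogenolysis.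

Step 4
Reactants: 4 1‑(benzyloxy)‑4‑bromo‑2‑methoxybenzene, 5 formaldehyde (as paraformaldehyde)
Product: 7 [4‑(benzyloxy)‑3‑methoxyphenyl]methanol, via aryllithium 6 (not isolated)
Conditions: n‑BuLi, THF, −78 °C; then (CH2O)n, −78 °C → rt; H2O
Reagents that add atoms: none
Why: Bromine–lithium exchange followed by 1,2‑addition of the aryllithium to formaldehyde installs the future C7' carbon.

Step 5
Reactants: 7 [4‑(benzyloxy)‑3‑methoxyphenyl]methanol
Product: 8 1‑(benzyloxy)‑4‑(bromomethyl)‑2‑methoxybenzene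
Conditions: PBr3 (0.4 equiv), Et2O, 0 °C; used directly
Reagents that add atoms: phosphorus tribromide, BrP(Br)Br
Why: Conversion of an activated benzylic alcohol to the bromide with PBr3 (nucleophilic substitution via the phosphite ester).

Step 6
Reactants: 3 4‑bromo‑2‑methoxyphenol
Product: 9 4‑bromo‑2‑chloro‑6‑methoxyphenol
Conditions: NCS (1.05 equiv), MeCN, 40 °C
Reagents that add atoms: N‑chlorosuccinimide, O=C1CCC(=O)N1Cl
Why: Electrophilic aromatic chlorination in which, with the para position blocked by bromine, the phenol directs chlorine to its only free ortho position (the later biaryl carbon).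

Step 7
Reactants: 9 4‑bromo‑2‑chloro‑6‑methoxyphenol
Product: 10 2‑(benzyloxy)‑5‑bromo‑1‑chloro‑3‑methoxybenzene
Conditions: BnBr, K2CO3, DMF, 50 °C
Reagents that add atoms: benzyl bromide, BrCc1ccccc1
Why: Williamson O‑benzylation of the di‑ortho‑substituted phenol.

Step 8
Reactants: 10 2‑(benzyloxy)‑5‑bromo‑1‑chloro‑3‑methoxybenzene, 5 formaldehyde (as paraformaldehyde)
Product: 12 [4‑(benzyloxy)‑3‑chloro‑5‑methoxyphenyl]methanol, via aryllithium 11 (not isolated)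
Conditions: n‑BuLi, THF, −78 °C; then (CH2O)n, −78 °C → rt; H2O
Reagents that add atoms: none
Why: Bromine–lithium exchange (C–Br reacts far faster than C–Cl at −78 °C, and the chlorine is meta to lithium so no aryne forms) followed by addition to formaldehyde.

Step 9
Reactants: 12 [4‑(benzyloxy)‑3‑chloro‑5‑methoxyphenyl]methanol
Product: 13 2‑(benzyloxy)‑5‑(bromomethyl)‑1‑chloro‑3‑methoxybenzene
Conditions: PBr3 (0.4 equiv), Et2O, 0 °C; used directly
Reagents that add atoms: phosphorus tribromide, BrP(Br)Br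
Why: Benzylic alcohol to bromide with PBr3, as in step 5.

Step 10
Reactants: 14 3‑(hydroxymethyl)cyclobutan‑1‑one
Product: 15 3‑[(benzyloxy)methyl]cyclobutan‑1‑one
Conditions: BnOC(=NH)CCl3 (1.3 equiv), TfOH (5 mol %), CH2Cl2–cyclohexane, 0 °C → rt
Reagents that add atoms: benzyl 2,2,2‑trichloroacetimidate, N=C(OCc1ccccc1)C(Cl)(Cl)Cl
Why: Acid‑catalysed trichloroacetimidate O‑benzylation, base‑free so that the strained enolisable ketone is untouched.

Step 11
Reactants: 15 3‑[(benzyloxy)methyl]cyclobutan‑1‑one, 10 2‑(benzyloxy)‑5‑bromo‑1‑chloro‑3‑methoxybenzene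
Product: 16 (2S,3S)‑2‑[4‑(benzyloxy)‑3‑chloro‑5‑methoxyphenyl]‑3‑[(benzyloxy)methyl]cyclobutan‑1‑one
Conditions: 15 (2 equiv), Pd(OAc)2 (5 mol %), P(o‑tol)3 (10 mol %), (2R,5R)‑2,5‑dimethylpyrrolidine (30 mol %), NaOAc (1.5 equiv), 1,4‑dioxane, 70 °C
Reagents that add atoms: none
Why: Proposed new method: enantioselective desymmetrising intermolecular α‑arylation of a prochiral 3‑substituted cyclobutanone by cooperative enamine/palladium catalysis, in which the C2‑symmetric amine condenses with 15 to two rapidly equilibrating diastereomeric enamines (C=C towards either enantiotopic CH2), the arylpalladium bromide formed by oxidative addition of the C–Br bond of 10 to zerovalent palladium (the C–Cl bond is inert with P(o‑tol)3) is attacked only by the enamine whose near methyl group and CH2OBn arm lie on the same face, anti to both, and reductive elimination with iminium hydrolysis gives the aryl ketone with C3 (later C8) fixed and C2 (later C7) trans to it (also the thermodynamic arrangement, since C2 is epimerisable), the steric model predicting (2S,3S) from the (2R,5R)‑amine (its antipode is available should the sense be reversed); the closest known reaction types are the racemic palladium/pyrrolidine α‑arylation of cyclopentanones with aryl bromides, the intramolecular palladium/enamine desymmetrisation of cyclobutanones and the amine‑catalysed desymmetrising aldol reaction of 3‑substituted cyclobutanones.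

Step 12
Reactants: 16 (2S,3S)‑2‑[4‑(benzyloxy)‑3‑chloro‑5‑methoxyphenyl]‑3‑[(benzyloxy)methyl]cyclobutan‑1‑one
Product: 17 (4R,5S)‑5‑[4‑(benzyloxy)‑3‑chloro‑5‑methoxyphenyl]‑4‑[(benzyloxy)methyl]oxolan‑2‑one
Conditions: mCPBA (1.2 equiv), CH2Cl2, 0 °C
Reagents that add atoms: 3‑chloroperbenzoic acid, OOC(=O)c1cccc(Cl)c1
Why: Baeyer–Villiger oxidation, the ring‑expanding key step, in which the electron‑rich secondary benzylic carbon of the Criegee adduct undergoes the 1,2‑shift from carbon to oxygen with retention, so the cyclobutanone becomes the five‑membered lactone that already holds O1, C7, C8, C8' and C9' of the oxolane with C7 (S) and C8 (R) in place.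

Step 13
Reactants: 17 (4R,5S)‑5‑[4‑(benzyloxy)‑3‑chloro‑5‑methoxyphenyl]‑4‑[(benzyloxy)methyl]oxolan‑2‑one, 8 1‑(benzyloxy)‑4‑(bromomethyl)‑2‑methoxybenzene
Product: 19 (3S,4R,5S)‑3‑[4‑(benzyloxy)‑3‑methoxybenzyl]‑5‑[4‑(benzyloxy)‑3‑chloro‑5‑methoxyphenyl]‑4‑[(benzyloxy)methyl]oxolan‑2‑one, via lithium enolate 18 (not isolated)
Conditions: LiN(i‑Pr)2 (1.1 equiv), THF, −78 °C; then 8 (1.2 equiv), −78 → −30 °C
Reagents that add atoms: none
Why: Lactone enolate alkylation in which the benzylic bromide enters anti to the C4 CH2OBn arm and forms the C8'–C7' bond (the new centre is made planar again in step 14).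

Step 14
Reactants: 19 (3S,4R,5S)‑3‑[4‑(benzyloxy)‑3‑methoxybenzyl]‑5‑[4‑(benzyloxy)‑3‑chloro‑5‑methoxyphenyl]‑4‑[(benzyloxy)methyl]oxolan‑2‑one
Product: 21 (3S,4R,5S)‑3‑[4‑(benzyloxy)‑3‑methoxybenzyl]‑5‑[4‑(benzyloxy)‑3‑chloro‑5‑methoxyphenyl]‑4‑[(benzyloxy)methyl]‑3‑hydroxyoxolan‑2‑one, via potassium enolate 20 (not isolated)
Conditions: KN(SiMe3)2 (1.3 equiv), THF, −78 °C; then 2‑(phenylsulfonyl)‑3‑phenyloxaziridine (1.5 equiv), −78 °C; AcOH
Reagents that add atoms: 2‑(phenylsulfonyl)‑3‑phenyloxaziridine, O=S(=O)(c1ccccc1)N1OC1c1ccccc1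
Why: Davis enolate hydroxylation in which the oxaziridine transfers oxygen to the tetrasubstituted potassium enolate on the face anti to the adjacent C4 arm, setting the C8' carbinol centre (OH cis to the aryl group, benzyl cis to the CH2OBn arm) as in the target.

Step 15
Reactants: 21 (3S,4R,5S)‑3‑[4‑(benzyloxy)‑3‑methoxybenzyl]‑5‑[4‑(benzyloxy)‑3‑chloro‑5‑methoxyphenyl]‑4‑[(benzyloxy)methyl]‑3‑hydroxyoxolan‑2‑one
Product: 23 (3S,4R,5S)‑3‑[4‑(benzyloxy)‑3‑methoxybenzyl]‑5‑[4‑(benzyloxy)‑3‑chloro‑5‑methoxyphenyl]‑4‑[(benzyloxy)methyl]oxolan‑3‑ol, via lactol 22 (not isolated)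
Conditions: i‑Bu2AlH (2.5 equiv), CH2Cl2, −78 °C; then Et3SiH (5 equiv), BF3·OEt2 (5 equiv), −78 → −30 °C
Reagents that add atoms: none
Why: Lactone‑to‑cyclic‑ether reduction in which i‑Bu2AlH stops at the lactol and BF3·OEt2/Et3SiH ionic hydrogenation of the derived oxocarbenium ion replaces C=O by CH2 without opening the ring, so all three stereocentres are kept.

Step 16
Reactants: 15 3‑[(benzyloxy)methyl]cyclobutan‑1‑one, 4 1‑(benzyloxy)‑4‑bromo‑2‑methoxybenzene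
Product: 24 (2S,3S)‑2‑[4‑(benzyloxy)‑3‑methoxyphenyl]‑3‑[(benzyloxy)methyl]cyclobutan‑1‑one
Conditions: 15 (2 equiv), Pd(OAc)2 (5 mol %), P(o‑tol)3 (10 mol %), (2R,5R)‑2,5‑dimethylpyrrolidine (30 mol %), NaOAc (1.5 equiv), 1,4‑dioxane, 70 °C
Reagents that add atoms: none
Why: Proposed new method: the same enantioselective desymmetrising enamine/palladium α‑arylation as in step 11, in which the chiral enamine of 15 attacks the arylpalladium bromide generated from 4 and zerovalent palladium anti to both the near methyl group and the C3 arm, fixing C3 and placing the aryl group trans at C2; the closest known reaction types are the racemic palladium/pyrrolidine α‑arylation of cyclopentanones and the intramolecular palladium/enamine desymmetrisation of cyclobutanones.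

Step 17
Reactants: 24 (2S,3S)‑2‑[4‑(benzyloxy)‑3‑methoxyphenyl]‑3‑[(benzyloxy)methyl]cyclobutan‑1‑one
Product: 25 (4R,5S)‑5‑[4‑(benzyloxy)‑3‑methoxyphenyl]‑4‑[(benzyloxy)methyl]oxolan‑2‑one
Conditions: mCPBA (1.2 equiv), CH2Cl2, 0 °C
Reagents that add atoms: 3‑chloroperbenzoic acid, OOC(=O)c1cccc(Cl)c1
Why: Baeyer–Villiger ring expansion with regioselective, stereoretentive 1,2‑shift of the benzylic carbon to oxygen, giving the oxolane ring of unit B.

Step 18
Reactants: 25 (4R,5S)‑5‑[4‑(benzyloxy)‑3‑methoxyphenyl]‑4‑[(benzyloxy)methyl]oxolan‑2‑one, 13 2‑(benzyloxy)‑5‑(bromomethyl)‑1‑chloro‑3‑methoxybenzene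
Product: 27 (3S,4R,5S)‑3‑[4‑(benzyloxy)‑3‑chloro‑5‑methoxybenzyl]‑5‑[4‑(benzyloxy)‑3‑methoxyphenyl]‑4‑[(benzyloxy)methyl]oxolan‑2‑one, via lithium enolate 26 (not isolated)
Conditions: LiN(i‑Pr)2 (1.1 equiv), THF, −78 °C; then 13 (1.2 equiv), −78 → −30 °C
Reagents that add atoms: none
Why: Lactone enolate alkylation anti to the C4 arm, forming the C8'–C7' bond of unit B with the chlorine handle on the benzyl ring.

Step 19
Reactants: 27 (3S,4R,5S)‑3‑[4‑(benzyloxy)‑3‑chloro‑5‑methoxybenzyl]‑5‑[4‑(benzyloxy)‑3‑methoxyphenyl]‑4‑[(benzyloxy)methyl]oxolan‑2‑one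
Product: 29 (3S,4R,5S)‑3‑[4‑(benzyloxy)‑3‑chloro‑5‑methoxybenzyl]‑5‑[4‑(benzyloxy)‑3‑methoxyphenyl]‑4‑[(benzyloxy)methyl]‑3‑hydroxyoxolan‑2‑one, via potassium enolate 28 (not isolated)
Conditions: KN(SiMe3)2 (1.3 equiv), THF, −78 °C; then 2‑(phenylsulfonyl)‑3‑phenyloxaziridine (1.5 equiv), −78 °C; AcOH
Reagents that add atoms: 2‑(phenylsulfonyl)‑3‑phenyloxaziridine, O=S(=O)(c1ccccc1)N1OC1c1ccccc1
Why: Davis enolate hydroxylation anti to the C4 arm sets the C8' centre of unit B exactly as in step 14.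

Step 20
Reactants: 29 (3S,4R,5S)‑3‑[4‑(benzyloxy)‑3‑chloro‑5‑methoxybenzyl]‑5‑[4‑(benzyloxy)‑3‑methoxyphenyl]‑4‑[(benzyloxy)methyl]‑3‑hydroxyoxolan‑2‑one
Product: 31 (3S,4R,5S)‑3‑[4‑(benzyloxy)‑3‑chloro‑5‑methoxybenzyl]‑5‑[4‑(benzyloxy)‑3‑methoxyphenyl]‑4‑[(benzyloxy)methyl]oxolan‑3‑ol, via lactol 30 (not isolated)
Conditions: i‑Bu2AlH (2.5 equiv), CH2Cl2, −78 °C; then Et3SiH (5 equiv), BF3·OEt2 (5 equiv), −78 → −30 °C
Reagents that add atoms: none
Why: Lactol formation and oxocarbenium ionic hydrogenation convert the lactone C=O into CH2 with the ring and its stereocentres intact.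

Step 21
Reactants: 31 (3S,4R,5S)‑3‑[4‑(benzyloxy)‑3‑chloro‑5‑methoxybenzyl]‑5‑[4‑(benzyloxy)‑3‑methoxyphenyl]‑4‑[(benzyloxy)methyl]oxolan‑3‑ol, 23 (3S,4R,5S)‑3‑[4‑(benzyloxy)‑3‑methoxybenzyl]‑5‑[4‑(benzyloxy)‑3‑chloro‑5‑methoxyphenyl]‑4‑[(benzyloxy)methyl]oxolan‑3‑ol
Product: 33 hexa‑O‑benzyl ether of the target (all four phenols and both primary alcohols benzylated), via pinacol boronate 32 (not isolated)
Conditions: 31, B2pin2 (1.05 equiv), Pd2(dba)3 (2 mol %), XPhos (8 mol %), KOAc (3 equiv), 1,4‑dioxane, 100 °C; then 23 (0.95 equiv), aq K3PO4 (3 equiv), 100 °C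
Reagents that add atoms: none
Why: Miyaura borylation followed by Suzuki–Miyaura cross‑coupling in one flask, in which the aryl chloride of 31 is converted to its boronate and couples with the aryl chloride of 23 to form the 5–5' biaryl bond between the C2‑aryl ring of unit A and the benzyl ring of unit B, the free tertiary alcohols being tolerated and no stereocentre touched.

Step 22
Reactants: 33 hexa‑O‑benzyl ether of the target
Product: 34 CNP0269573.1 (target)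
Conditions: H2 (1 atm), Pd/C (10 wt % palladium on carbon), EtOAc–MeOH, rt; stop at full debenzylation
Reagents that add atoms: none
Why: Catalytic hydrogenolysis of the six benzyl ethers, in which aryl and primary alkyl benzyl ethers are cleaved faster than the cyclic 2‑aryloxolane C–O bonds, so stopping at full debenzylation gives the target with all six stereocentres unchanged.

**Compound list**

1 | catechol (benzene‑1,2‑diol) | Oc1ccccc1O | starting material
2 | guaiacol (2‑methoxyphenol) | COc1ccccc1O | intermediate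
3 | 4‑bromo‑2‑methoxyphenol | COc1cc(Br)ccc1O | intermediate
4 | 1‑(benzyloxy)‑4‑bromo‑2‑methoxybenzene | COc1cc(Br)ccc1OCc1ccccc1 | intermediate
5 | formaldehyde | C=O | starting material
6 | [4‑(benzyloxy)‑3‑methoxyphenyl]lithium | [Li]c1ccc(OCc2ccccc2)c(OC)c1 | intermediate
7 | [4‑(benzyloxy)‑3‑methoxyphenyl]methanol | COc1cc(CO)ccc1OCc1ccccc1 | intermediate
8 | 1‑(benzyloxy)‑4‑(bromomethyl)‑2‑methoxybenzene | COc1cc(CBr)ccc1OCc1ccccc1 | intermediate
9 | 4‑bromo‑2‑chloro‑6‑methoxyphenol | COc1cc(Br)cc(Cl)c1O | intermediate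
10 | 2‑(benzyloxy)‑5‑bromo‑1‑chloro‑3‑methoxybenzene | COc1cc(Br)cc(Cl)c1OCc1ccccc1 | intermediate
11 | [4‑(benzyloxy)‑3‑chloro‑5‑methoxyphenyl]lithium | [Li]c1cc(OC)c(OCc2ccccc2)c(Cl)c1 | intermediate
12 | [4‑(benzyloxy)‑3‑chloro‑5‑methoxyphenyl]methanol | COc1cc(CO)cc(Cl)c1OCc1ccccc1 | intermediate
13 | 2‑(benzyloxy)‑5‑(bromomethyl)‑1‑chloro‑3‑methoxybenzene | COc1cc(CBr)cc(Cl)c1OCc1ccccc1 | intermediate
14 | 3‑(hydroxymethyl)cyclobutan‑1‑one | O=C1CC(CO)C1 | starting material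
15 | 3‑[(benzyloxy)methyl]cyclobutan‑1‑one | O=C1CC(COCc2ccccc2)C1 | intermediate
16 | (2S,3S)‑2‑[4‑(benzyloxy)‑3‑chloro‑5‑methoxyphenyl]‑3‑[(benzyloxy)methyl]cyclobutan‑1‑one | C1C(=O)[C@H](c2cc(OC)c(OCc3ccccc3)c(Cl)c2)[C@H]1COCc1ccccc1 | intermediate
17 | (4R,5S)‑5‑[4‑(benzyloxy)‑3‑chloro‑5‑methoxyphenyl]‑4‑[(benzyloxy)methyl]oxolan‑2‑one | C1C(=O)O[C@H](c2cc(OC)c(OCc3ccccc3)c(Cl)c2)[C@H]1COCc1ccccc1 | intermediate
18 | lithium enolate of 17 | C1=C(O[Li])O[C@H](c2cc(OC)c(OCc3ccccc3)c(Cl)c2)[C@H]1COCc1ccccc1 | intermediate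
19 | (3S,4R,5S)‑3‑[4‑(benzyloxy)‑3‑methoxybenzyl]‑5‑[4‑(benzyloxy)‑3‑chloro‑5‑methoxyphenyl]‑4‑[(benzyloxy)methyl]oxolan‑2‑one | COc1cc(C[C@@H]2C(=O)O[C@H](c3cc(OC)c(OCc4ccccc4)c(Cl)c3)[C@H]2COCc2ccccc2)ccc1OCc1ccccc1 | intermediate
20 | potassium enolate of 19 | COc1cc(CC2=C(O[K])O[C@H](c3cc(OC)c(OCc4ccccc4)c(Cl)c3)[C@H]2COCc2ccccc2)ccc1OCc1ccccc1 | intermediate
21 | (3S,4R,5S)‑3‑[4‑(benzyloxy)‑3‑methoxybenzyl]‑5‑[4‑(benzyloxy)‑3‑chloro‑5‑methoxyphenyl]‑4‑[(benzyloxy)methyl]‑3‑hydroxyoxolan‑2‑one | COc1cc(C[C@@]2(O)C(=O)O[C@H](c3cc(OC)c(OCc4ccccc4)c(Cl)c3)[C@H]2COCc2ccccc2)ccc1OCc1ccccc1 | intermediate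
22 | (2RS,3S,4R,5S)‑3‑[4‑(benzyloxy)‑3‑methoxybenzyl]‑5‑[4‑(benzyloxy)‑3‑chloro‑5‑methoxyphenyl]‑4‑[(benzyloxy)methyl]oxolane‑2,3‑diol (lactol, anomer mixture) | COc1cc(C[C@@]2(O)C(O)O[C@H](c3cc(OC)c(OCc4ccccc4)c(Cl)c3)[C@H]2COCc2ccccc2)ccc1OCc1ccccc1 | intermediate
23 | (3S,4R,5S)‑3‑[4‑(benzyloxy)‑3‑methoxybenzyl]‑5‑[4‑(benzyloxy)‑3‑chloro‑5‑methoxyphenyl]‑4‑[(benzyloxy)methyl]oxolan‑3‑ol | COc1cc(C[C@@]2(O)CO[C@H](c3cc(OC)c(OCc4ccccc4)c(Cl)c3)[C@H]2COCc2ccccc2)ccc1OCc1ccccc1 | intermediate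
24 | (2S,3S)‑2‑[4‑(benzyloxy)‑3‑methoxyphenyl]‑3‑[(benzyloxy)methyl]cyclobutan‑1‑one | C1C(=O)[C@H](c2ccc(OCc3ccccc3)c(OC)c2)[C@H]1COCc1ccccc1 | intermediate
25 | (4R,5S)‑5‑[4‑(benzyloxy)‑3‑methoxyphenyl]‑4‑[(benzyloxy)methyl]oxolan‑2‑one | C1C(=O)O[C@H](c2ccc(OCc3ccccc3)c(OC)c2)[C@H]1COCc1ccccc1 | intermediate
26 | lithium enolate of 25 | C1=C(O[Li])O[C@H](c2ccc(OCc3ccccc3)c(OC)c2)[C@H]1COCc1ccccc1 | intermediate
27 | (3S,4R,5S)‑3‑[4‑(benzyloxy)‑3‑chloro‑5‑methoxybenzyl]‑5‑[4‑(benzyloxy)‑3‑methoxyphenyl]‑4‑[(benzyloxy)methyl]oxolan‑2‑one | COc1cc(C[C@@H]2C(=O)O[C@H](c3ccc(OCc4ccccc4)c(OC)c3)[C@H]2COCc2ccccc2)cc(Cl)c1OCc1ccccc1 | intermediate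
28 | potassium enolate of 27 | COc1cc(CC2=C(O[K])O[C@H](c3ccc(OCc4ccccc4)c(OC)c3)[C@H]2COCc2ccccc2)cc(Cl)c1OCc1ccccc1 | intermediate
29 | (3S,4R,5S)‑3‑[4‑(benzyloxy)‑3‑chloro‑5‑methoxybenzyl]‑5‑[4‑(benzyloxy)‑3‑methoxyphenyl]‑4‑[(benzyloxy)methyl]‑3‑hydroxyoxolan‑2‑one | COc1cc(C[C@@]2(O)C(=O)O[C@H](c3ccc(OCc4ccccc4)c(OC)c3)[C@H]2COCc2ccccc2)cc(Cl)c1OCc1ccccc1 | intermediate
30 | (2RS,3S,4R,5S)‑3‑[4‑(benzyloxy)‑3‑chloro‑5‑methoxybenzyl]‑5‑[4‑(benzyloxy)‑3‑methoxyphenyl]‑4‑[(benzyloxy)methyl]oxolane‑2,3‑diol (lactol, anomer mixture) | COc1cc(C[C@@]2(O)C(O)O[C@H](c3ccc(OCc4ccccc4)c(OC)c3)[C@H]2COCc2ccccc2)cc(Cl)c1OCc1ccccc1 | intermediate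
31 | (3S,4R,5S)‑3‑[4‑(benzyloxy)‑3‑chloro‑5‑methoxybenzyl]‑5‑[4‑(benzyloxy)‑3‑methoxyphenyl]‑4‑[(benzyloxy)methyl]oxolan‑3‑ol | COc1cc(C[C@@]2(O)CO[C@H](c3ccc(OCc4ccccc4)c(OC)c3)[C@H]2COCc2ccccc2)cc(Cl)c1OCc1ccccc1 | intermediate
32 | pinacol boronate of 31 (Cl replaced by 4,4,5,5‑tetramethyl‑1,3,2‑dioxaborolan‑2‑yl) | COc1cc(C[C@@]2(O)CO[C@H](c3ccc(OCc4ccccc4)c(OC)c3)[C@H]2COCc2ccccc2)cc(B2OC(C)(C)C(C)(C)O2)c1OCc1ccccc1 | intermediate
33 | hexa‑O‑benzyl ether of the target (5–5' biaryl of the two protected olivil units) | COc1cc(C[C@@]2(O)CO[C@H](c3cc(OC)c(OCc7ccccc7)c(-c4cc(C[C@@]5(O)CO[C@H](c6ccc(OCc7ccccc7)c(OC)c6)[C@H]5COCc5ccccc5)cc(OC)c4OCc4ccccc4)c3)[C@H]2COCc2ccccc2)ccc1OCc1ccccc1 | intermediate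
34 | CNP0269573.1 | COc1cc(C[C@@]2(O)CO[C@H](c3cc(OC)c(O)c(-c4cc(C[C@@]5(O)CO[C@H](c6ccc(O)c(OC)c6)[C@H]5CO)cc(OC)c4O)c3)[C@H]2CO)ccc1O | target

**Totals and risks**

Total step count: 22. Longest linear sequence: 11 steps (1, 2, 6, 7, 11, 12, 13, 14, 15, 21, 22).

Most likely to fail, first: step 11 (and its twin, step 16), the proposed desymmetrising α‑arylation. The hindered enamine may turn over slowly, the strained ketone may ring‑open or self‑condense, 2,4‑diarylation may compete, and the enantioselectivity rests on a steric model. The fallback uses known chemistry, sets out from 10 and returns at 16. Palladium‑catalysed α‑arylation of N,N‑dimethylacetamide with 10 (KN(SiMe3)2, Pd(dba)2, BINAP, dioxane, 100 °C) gives 2‑[4‑(benzyloxy)‑3‑chloro‑5‑methoxyphenyl]‑N,N‑dimethylacetamide F1. Activation with Tf2O and 2,4,6‑collidine and Ghosez‑type [2+2] cycloaddition with allyl benzyl ether F2 (made from prop‑2‑en‑1‑ol, NaH and BnBr), then aqueous NaHCO3 hydrolysis, gives the racemic trans‑cyclobutanone. This is 16 together with its (2R,3R)‑enantiomer F3; preparative chiral SFC separates them and 16 rejoins the route at step 12. For step 16 the same detour starts from 4.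

Second: step 14 (and its twin, step 19), the enolate hydroxylation that creates the tetrasubstituted C8' centre. The oxidant must approach cis to the C5 aryl group, and the hindered enolate may add to the sulfonimine by‑product or react sluggishly. The fallback sets out from 17 and returns at 21, bypassing step 13 and bromide 8. Enolate 18 is trapped with [Me2N=CH2]I to give the Mannich base (3R,4R,5S)‑5‑[4‑(benzyloxy)‑3‑chloro‑5‑methoxyphenyl]‑4‑[(benzyloxy)methyl]‑3‑[(dimethylamino)methyl]oxolan‑2‑one F4. Quaternisation with MeI and NaHCO3‑induced elimination give the α‑methylene lactone (4R,5S)‑5‑[4‑(benzyloxy)‑3‑chloro‑5‑methoxyphenyl]‑4‑[(benzyloxy)methyl]‑3‑methylideneoxolan‑2‑one F5. Nucleophilic epoxidation (t‑BuOOH, DBU) anti to the CH2OBn arm gives the spiro‑epoxide (3R,6S,7R)‑6‑[4‑(benzyloxy)‑3‑chloro‑5‑methoxyphenyl]‑7‑[(benzyloxy)methyl]‑1,5‑dioxaspiro[2.4]heptan‑4‑one F6. Its CH2 terminus is opened by [4‑(benzyloxy)‑3‑methoxyphenyl]magnesium bromide F7 (from 4 and Mg) with catalytic CuI at −40 °C, giving 21 directly. For step 19 the same detour starts from 25 and uses the aryl bromide 10.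

Third: step 15 (and its twin, step 20), the one‑flask lactone‑to‑ether reduction. BF3·OEt2 may ionise the electron‑rich 2‑aryl C7–O bond, leading to reduction at C7 or Friedel–Crafts closure onto the benzyl ring, and the α‑hydroxy oxocarbenium ion forms slowly. The fallback sets out from 21 and returns at 23. LiAlH4 (THF, 0 °C) opens the lactone to (2S,3R,4S)‑2‑[4‑(benzyloxy)‑3‑methoxybenzyl]‑4‑[4‑(benzyloxy)‑3‑chloro‑5‑methoxyphenyl]‑3‑[(benzyloxy)methyl]butane‑1,2,4‑triol F8. Catalytic camphorsulfonic acid in CH2Cl2 at 0 °C ionises the p‑benzyloxybenzylic alcohol and the primary hydroxyl closes the oxolane under thermodynamic control (aryl trans to the CH2OBn arm), giving 23. For step 20 the same detour starts from 29 and ends at 31.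

**Further compounds**

F1 | step 11 | 2‑[4‑(benzyloxy)‑3‑chloro‑5‑methoxyphenyl]‑N,N‑dimethylacetamide | CN(C)C(=O)Cc1cc(OC)c(OCc2ccccc2)c(Cl)c1
F2 | step 11 | allyl benzyl ether, [(prop‑2‑en‑1‑yloxy)methyl]benzene | C=CCOCc1ccccc1
F3 | step 11 | (2R,3R)‑2‑[4‑(benzyloxy)‑3‑chloro‑5‑methoxyphenyl]‑3‑[(benzyloxy)methyl]cyclobutan‑1‑one (enantiomer of 16) | C1C(=O)[C@@H](c2cc(OC)c(OCc3ccccc3)c(Cl)c2)[C@@H]1COCc1ccccc1
F4 | step 14 | (3R,4R,5S)‑5‑[4‑(benzyloxy)‑3‑chloro‑5‑methoxyphenyl]‑4‑[(benzyloxy)methyl]‑3‑[(dimethylamino)methyl]oxolan‑2‑one | CN(C)C[C@@H]1C(=O)O[C@H](c2cc(OC)c(OCc3ccccc3)c(Cl)c2)[C@H]1COCc1ccccc1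
F5 | step 14 | (4R,5S)‑5‑[4‑(benzyloxy)‑3‑chloro‑5‑methoxyphenyl]‑4‑[(benzyloxy)methyl]‑3‑methylideneoxolan‑2‑one | C=C1C(=O)O[C@H](c2cc(OC)c(OCc3ccccc3)c(Cl)c2)[C@H]1COCc1ccccc1
F6 | step 14 | (3R,6S,7R)‑6‑[4‑(benzyloxy)‑3‑chloro‑5‑methoxyphenyl]‑7‑[(benzyloxy)methyl]‑1,5‑dioxaspiro[2.4]heptan‑4‑one (epoxide oxygen trans to the CH2OBn arm) | C1O[C@@]12C(=O)O[C@H](c3cc(OC)c(OCc4ccccc4)c(Cl)c3)[C@H]2COCc1ccccc1
F7 | step 14 | [4‑(benzyloxy)‑3‑methoxyphenyl]magnesium bromide | Br[Mg]c1ccc(OCc2ccccc2)c(OC)c1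
F8 | step 15 | (2S,3R,4S)‑2‑[4‑(benzyloxy)‑3‑methoxybenzyl]‑4‑[4‑(benzyloxy)‑3‑chloro‑5‑methoxyphenyl]‑3‑[(benzyloxy)methyl]butane‑1,2,4‑triol | COc1cc(C[C@@](O)(CO)[C@H](COCc2ccccc2)[C@H](O)c2cc(OC)c(OCc3ccccc3)c(Cl)c2)ccc1OCc1ccccc1
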